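Ring A of the flavone is taken apart at C8–C8a, C6–C7 and C4a–C8a, so the crowded C8–aryl bond is never made by coupling; it is carried into the synthesis on an aryl siloxyalkyne. One thermal vinylketene–alkyne benzannulation between {[(2,4-dimethoxyphenyl)ethynyl]oxy}triisopropylsilane and 3-ethoxycyclobut-2-en-1-one should build this whole ring, exploiting its phloroglucinol pattern: the oxygen on C8a emerges as a free phenol, that on C7 as a silyl ether and that on C5 as an ethyl ether, with the resorcinol-type aryl group on C8. Rings C and B are then hung on the free phenol, and the coumarin lactone is annulated onto the resorcinol ring last.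

Key step: step 3

Assumption: the axis between flavone C8 and coumarin C6 carries no descriptor in the target and is treated as freely rotating, so no atropisomer control is planned.

Step 1
Reactants: 1 methyl 2,4-dimethoxybenzoate
Product: 3 {[(2,4-dimethoxyphenyl)ethynyl]oxy}tri(propan-2-yl)silane, via lithium ynolate 2 (not isolated)
Conditions: CH2Br2, lithium 2,2,6,6-tetramethylpiperidide, THF, −78 °C; n-BuLi, −78 → 0 °C; iPr3SiCl, −78 °C → rt
Reagents that add atoms: dibromomethane BrCBr; chlorotri(propan-2-yl)silane CC(C)[Si](Cl)(C(C)C)C(C)C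
Why: Kowalski ester homologation: dibromomethyllithium addition, bromine–lithium exchange and 1,2-aryl shift should give lithium ynolate 2, which the bulky silyl chloride traps on oxygen to give the siloxyalkyne.

Step 2
Reactants: 4 acetone; 5 ethoxyacetylene
Product: 7 3-ethoxycyclobut-2-en-1-one, via ketene 6 (not isolated)
Conditions: 4, hot-filament pyrolysis (ketene generator); ketene stream into 5, CH2Cl2, 0 °C
Reagents that add atoms: none
Why: Thermal ketene–alkyne [2+2] cycloaddition: the terminal carbon of the ynol ether is the nucleophile and bonds to the ketene carbonyl carbon, so the ethoxy group should end on C3 of the cyclobutenone.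

Step 3
Reactants: 3 {[(2,4-dimethoxyphenyl)ethynyl]oxy}tri(propan-2-yl)silane; 7 3-ethoxycyclobut-2-en-1-one
Product: 12 2-(2,4-dimethoxyphenyl)-5-ethoxy-3-{[tri(propan-2-yl)silyl]oxy}phenol, via vinylketene 8 (not isolated), via vinylcyclobutenone 9 (not isolated), via dienylketene 10 (not isolated), via cyclohexadienone 11 (not isolated)
Conditions: PhMe (degassed), 80 °C then 110 °C, sealed tube; 7 added slowly
Reagents that add atoms: none
Why: Heating should open 7 by 4π-electrocyclic ring opening to (1-ethoxyvinyl)ketene 8, whose ketene C=C adds to the siloxyalkyne in a [2+2] cycloaddition to give vinylcyclobutenone 9; reversible 4π opening of 9 gives dienylketene 10, which closes to cyclohexadienone 11 and tautomerises to phenol 12. The closest known reaction type is the Danheiser benzannulation of cyclobutenones with triisopropylsiloxyalkynes to 3-siloxyphenols; the 3-alkoxy group on the cyclobutenone and the aryl group on the alkyne are little-explored variations, which is why the temperature is ramped. Ring A is closed as a six-membered carbocycle by thermal disrotatory 6π-electrocyclization (C4a–C8a), after the [2+2] step has made C8–C8a and C6–C7. No stereocenter survives, since the sp3 carbons of 9 and 11 are lost on ring opening and aromatization. The selectivity required is the regiochemistry of the [2+2] step, secured by the oxygen lone pair of the siloxyalkyne, which makes the aryl-bearing carbon nucleophilic so that it bonds to the electrophilic ketene carbonyl carbon; the aryl group thus ends ortho to the new hydroxyl, the siloxy group meta to it and the ethoxy group para to the aryl group. Slow addition of 7 keeps the concentration of 8 low and should limit ketene self-reaction and O-acylation of 12.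

Step 4
Reactants: 12 2-(2,4-dimethoxyphenyl)-5-ethoxy-3-{[tri(propan-2-yl)silyl]oxy}phenol; 13 methyl 3-(4-methoxyphenyl)prop-2-ynoate
Product: 14 methyl (Z)-3-[2-(2,4-dimethoxyphenyl)-5-ethoxy-3-{[tri(propan-2-yl)silyl]oxy}phenoxy]-3-(4-methoxyphenyl)prop-2-enoate
Conditions: Cs2CO3 (0.3 equiv), MeCN, 70 °C
Reagents that add atoms: none
Why: Oxa-Michael addition: the phenoxide of the only free hydroxyl (the future O1 on C8a) adds to the β-carbon of the ynoate with anti protonation, which should give mainly the Z enol ether, while the silyl ether keeps the C7 oxygen from reacting.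

Step 5
Reactants: 14 methyl (Z)-3-[2-(2,4-dimethoxyphenyl)-5-ethoxy-3-{[tri(propan-2-yl)silyl]oxy}phenoxy]-3-(4-methoxyphenyl)prop-2-enoate
Product: 15 8-(2,4-dimethoxyphenyl)-5-ethoxy-7-hydroxy-2-(4-methoxyphenyl)-4H-chromen-4-one
Conditions: P2O5/MeSO3H (1:10 w/w), 50 °C; then ice/H2O
Reagents that add atoms: none
Why: Intramolecular Friedel–Crafts acylation by the ester (chromone closure of a β-aryloxycinnamate, the oxygen analogue of acid-mediated 4-quinolone cyclisations) can reach only C4a, which three oxygen substituents activate; the acid also equilibrates the alkene geometry and removes the silyl group.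

Step 6
Reactants: 15 8-(2,4-dimethoxyphenyl)-5-ethoxy-7-hydroxy-2-(4-methoxyphenyl)-4H-chromen-4-one
Product: 16 8-(2,4-dihydroxyphenyl)-5,7-dihydroxy-2-(4-hydroxyphenyl)-4H-chromen-4-one
Conditions: BBr3 (excess), CH2Cl2, −78 °C → rt; then MeOH, H2O
Reagents that add atoms: none
Why: Lewis acid ether cleavage with BBr3, standard for polyalkoxyflavones, should remove the three methyl groups and the chelation-activated ethyl group at O5 without touching the pyranone.

Step 7
Reactants: 16 8-(2,4-dihydroxyphenyl)-5,7-dihydroxy-2-(4-hydroxyphenyl)-4H-chromen-4-one; 17 propiolic acid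
Product: 18 5,7-dihydroxy-8-(7-hydroxy-2-oxo-2H-chromen-6-yl)-2-(4-hydroxyphenyl)-4H-chromen-4-one
Conditions: 17 (1.5 equiv), MeSO3H, 50 °C
Reagents that add atoms: none
Why: Pechmann condensation with propiolic acid: in MeSO3H the flavone carbonyl is protonated (4-hydroxyflavylium), which deactivates rings A and B, so hydroarylation and lactonisation should take place on the pendant resorcinol ring at the carbon para to its 2-hydroxyl and ortho to its 4-hydroxyl, the position between the two hydroxyls being crowded.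

Compound list
1 | methyl 2,4-dimethoxybenzoate | COC(=O)c1ccc(OC)cc1OC | starting material
2 | lithium 2-(2,4-dimethoxyphenyl)ethynolate | [Li+].[O-]C#Cc1ccc(OC)cc1OC | intermediate (not isolated)
3 | {[(2,4-dimethoxyphenyl)ethynyl]oxy}tri(propan-2-yl)silane | COc1ccc(C#CO[Si](C(C)C)(C(C)C)C(C)C)c(OC)c1 | intermediate
4 | acetone | CC(C)=O | starting material
5 | ethoxyacetylene (ethoxyethyne) | CCOC#C | starting material
6 | ketene | C=C=O | intermediate (not isolated)
7 | 3-ethoxycyclobut-2-en-1-one | CCOC1=CC(=O)C1 | intermediate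
8 | 3-ethoxybuta-1,3-dien-1-one, (1-ethoxyvinyl)ketene | C=C(OCC)C=C=O | intermediate (not isolated)
9 | 2-(2,4-dimethoxyphenyl)-4-(1-ethoxyethenyl)-3-{[tri(propan-2-yl)silyl]oxy}cyclobut-2-en-1-one, racemic | C=C(OCC)C1C(=O)C(c2ccc(OC)cc2OC)=C1O[Si](C(C)C)(C(C)C)C(C)C | intermediate (not isolated)
10 | (3E)-2-(2,4-dimethoxyphenyl)-5-ethoxy-3-{[tri(propan-2-yl)silyl]oxy}hexa-1,3,5-trien-1-one, the isomer able to cyclise | O=C=C(c1ccc(OC)cc1OC)/C(O[Si](C(C)C)(C(C)C)C(C)C)=C\C(OCC)=C | intermediate (not isolated)
11 | 2-(2,4-dimethoxyphenyl)-5-ethoxy-3-{[tri(propan-2-yl)silyl]oxy}cyclohexa-2,4-dien-1-one | CCOC1=CC(O[Si](C(C)C)(C(C)C)C(C)C)=C(c2ccc(OC)cc2OC)C(=O)C1 | intermediate (not isolated)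
12 | 2-(2,4-dimethoxyphenyl)-5-ethoxy-3-{[tri(propan-2-yl)silyl]oxy}phenol | CCOc1cc(O)c(-c2ccc(OC)cc2OC)c(O[Si](C(C)C)(C(C)C)C(C)C)c1 | intermediate
13 | methyl 3-(4-methoxyphenyl)prop-2-ynoate | COc1ccc(C#CC(=O)OC)cc1 | starting material
14 | methyl (Z)-3-[2-(2,4-dimethoxyphenyl)-5-ethoxy-3-{[tri(propan-2-yl)silyl]oxy}phenoxy]-3-(4-methoxyphenyl)prop-2-enoate | COC(=O)/C=C(\Oc1cc(OCC)cc(O[Si](C(C)C)(C(C)C)C(C)C)c1-c1ccc(OC)cc1OC)c1ccc(OC)cc1 | intermediate
15 | 8-(2,4-dimethoxyphenyl)-5-ethoxy-7-hydroxy-2-(4-methoxyphenyl)-4H-chromen-4-one | CCOc1cc(O)c(-c2ccc(OC)cc2OC)c2oc(-c3ccc(OC)cc3)cc(=O)c12 | intermediate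
16 | 8-(2,4-dihydroxyphenyl)-5,7-dihydroxy-2-(4-hydroxyphenyl)-4H-chromen-4-one | O=c1cc(-c2ccc(O)cc2)oc2c(-c3ccc(O)cc3O)c(O)cc(O)c12 | intermediate
17 | propiolic acid (prop-2-ynoic acid) | C#CC(=O)O | starting material
18 | 5,7-dihydroxy-8-(7-hydroxy-2-oxo-2H-chromen-6-yl)-2-(4-hydroxyphenyl)-4H-chromen-4-one | O=c1ccc2cc(-c3c(O)cc(O)c4c(=O)cc(-c5ccc(O)cc5)oc34)c(O)cc2o1 | target

Total step count: 7. Longest linear sequence: 6 steps (steps 1, 3, 4, 5, 6, 7).

Steps most likely to fail

Step 3. The donor-stabilised cyclobutenone may open too slowly, or the enol-ether-bearing vinylketene may oligomerise or acylate the product phenol faster than the alkyne captures it. The fallback makes the C8–aryl bond by cross-coupling on a finished flavone instead of by ring construction. It sets out from 13: Cs2CO3-mediated addition of 3,5-dimethoxyphenol gives methyl (Z)-3-(3,5-dimethoxyphenoxy)-3-(4-methoxyphenyl)prop-2-enoate F1, and P2O5/MeSO3H closes it to 5,7-dimethoxy-2-(4-methoxyphenyl)-4H-chromen-4-one F2. Iodination with I2/CF3CO2Ag, which is expected at C8 in 5-alkoxyflavones, gives 8-iodo-5,7-dimethoxy-2-(4-methoxyphenyl)-4H-chromen-4-one F3. Suzuki–Miyaura coupling with 2,4-dimethoxyphenylboronic acid (Pd(OAc)2, SPhos, K3PO4, PhMe/H2O) gives 8-(2,4-dimethoxyphenyl)-5,7-dimethoxy-2-(4-methoxyphenyl)-4H-chromen-4-one F4. BBr3 then cleaves all five methyl ethers, and the route is rejoined at 16.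

Step 7. The annulation may stray onto C6 of ring A or onto ring B, or the five phenols may be esterified and degraded in hot acid. The fallback forms the coumarin C–C bond at the ether stage and lets the lactone close during deprotection. It sets out from 15: Fujiwara hydroarylation of ethyl propiolate (Pd(OAc)2 cat., CF3CO2H/CH2Cl2, rt) should alkenylate the dimethoxyphenyl ring para to its 2-methoxy group, the chromone being protonated and unreactive in this medium. This gives ethyl (Z)-3-{5-[5-ethoxy-7-hydroxy-2-(4-methoxyphenyl)-4-oxo-4H-chromen-8-yl]-2,4-dimethoxyphenyl}prop-2-enoate F5. BBr3 then cleaves all ethers, and the hydroxyl freed next to the Z-acrylate lactonises, which returns the route at 18.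

Step 4. The conjugate addition may stall at the hindered phenoxide, or base-induced silyl loss may open the way to double addition. The fallback attaches the three-carbon unit through carbon first. It sets out from 12: Bu4NF in THF removes the silyl group to give 2-(2,4-dimethoxyphenyl)-5-ethoxybenzene-1,3-diol F6, whose two open ring positions are equivalent by symmetry, so acylation needs no regiocontrol. Friedel–Crafts acylation with (E)-4-methoxycinnamoyl chloride and BF3·OEt2 gives (E)-1-[3-(2,4-dimethoxyphenyl)-6-ethoxy-2,4-dihydroxyphenyl]-3-(4-methoxyphenyl)prop-2-en-1-one F7. Oxidative cyclisation of this 2'-hydroxychalcone (I2 cat., DMSO, 120 °C) returns the route at 15.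

Further compounds
F1 | step 3 | methyl (Z)-3-(3,5-dimethoxyphenoxy)-3-(4-methoxyphenyl)prop-2-enoate | COC(=O)/C=C(\Oc1cc(OC)cc(OC)c1)c1ccc(OC)cc1
F2 | step 3 | 5,7-dimethoxy-2-(4-methoxyphenyl)-4H-chromen-4-one | COc1ccc(cc1)-c1cc(=O)c2c(OC)cc(OC)cc2o1
F3 | step 3 | 8-iodo-5,7-dimethoxy-2-(4-methoxyphenyl)-4H-chromen-4-one | COc1ccc(cc1)-c1cc(=O)c2c(OC)cc(OC)c(I)c2o1
F4 | step 3 | 8-(2,4-dimethoxyphenyl)-5,7-dimethoxy-2-(4-methoxyphenyl)-4H-chromen-4-one | COc1ccc(cc1)-c1cc(=O)c2c(OC)cc(OC)c(-c3ccc(OC)cc3OC)c2o1
F5 | step 7 | ethyl (Z)-3-{5-[5-ethoxy-7-hydroxy-2-(4-methoxyphenyl)-4-oxo-4H-chromen-8-yl]-2,4-dimethoxyphenyl}prop-2-enoate | CCOC(=O)/C=C\c1cc(-c2c(O)cc(OCC)c3c(=O)cc(-c4ccc(OC)cc4)oc23)c(OC)cc1OC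
F6 | step 4 | 2-(2,4-dimethoxyphenyl)-5-ethoxybenzene-1,3-diol | CCOc1cc(O)c(-c2ccc(OC)cc2OC)c(O)c1
F7 | step 4 | (E)-1-[3-(2,4-dimethoxyphenyl)-6-ethoxy-2,4-dihydroxyphenyl]-3-(4-methoxyphenyl)prop-2-en-1-one | CCOc1cc(O)c(-c2ccc(OC)cc2OC)c(O)c1C(=O)/C=C/c1ccc(OC)cc1
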